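(The numbers in the tables are calculated with constants of no real substance, and the scatter is random.)

To the colleague who asked for a quick number on the flask at 0.30 M:

| flask | substrate | remark | time |
|---|---|---|---|
| ochre | 0.15 M | run made earlier |  |
| grey | 0.60 M | run made earlier |  |
| flask | 0.30 M |  | 20 min |

- ochre (time / min: target / %, isomer of the product A / %): 1.50: 6.8, 0; 3.00: 11.0, 0.6; 5.00: 16.6, 3.0; 6.00: 18.1, 4.5; 8.00: 23.7, 5.6; 10.0: 26.6, 7.2; 12.0: 31.7, 8.9
- grey (time / min: target / %, isomer of the product A / %): 1.00: 6.8, 1.2; 1.33: 5.1, 1.0; 2.00: 7.8, 1.3; 3.00: 13.8, 1.2; 5.00: 18.7, 1.1; 8.00: 26.4, 2.0; 12.0: 39.3, 3.1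

(scatter of a reading: 1 percentage point)

* share of target in target plus isomer of the product A at 30 s
* share of target in target plus isomer of the product A at 20 min
* which of target and isomer of the product A there is more of at 20 min

- a reading or a percentage of target counts all its forms, free or not

In the ochre run, isomer of the product A reads 0 % at 1.50 min while target already reads 6.8 %. Read against a scatter of 1 percentage point, this induction period points to a consecutive reaction, with the isomer formed from target. The useful count is then the number of turnovers n = κ·t, where κ is the turnovers of target into the isomer per minute. While n is well below one and target is made at a steady rate, target grows linearly and the isomer as the square of time: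

c(isomer of the product A) / c(target) = n/2

Pooling the ochre readings from 3.00 min to 6.00 min gives the reading

κ = 0.0721 min⁻¹

Taking κ over from the ochre run, in the flask at 30 s:

n = 0.0361, so the share of target is 98.2 %

The forecast gives 90 % there, from “a small early burst”. This reckoning differs: the grey reading of 1.2 % at 1.00 min stands against a scatter of 1 point, and no burst is counted. At 20 min in the flask, n reaches 1.44, above one and outside the rule, so this reckoning gives no number of its own there and the forecast's 85 %, with target ahead, stands for that time.

The flask gives 98.3 % at 30 s and 87.3 % at 20 min, with target ahead. At 2.00 min crystals in the flask stand at 0 %. There n/2 gives 0.0721, and the flask holds isomer of the product A to target in a ratio of 0.0706.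

    substrate ⇌ target (K = 2.70, k = 0.0463 min⁻¹)
    target ⇌ isomer of the product A (K = 0.950, k = 0.0679 min⁻¹)
    isomer of the product A ⇌ isomer of the product B (K = 0.127, k = 0.00325 min⁻¹)
    isomer of the product B ⇌ substrate (k = 0.0171 min⁻¹)
    crystals ⇌ target, rate k5*(cs5 - [target]) while solid is left; crystals form when [target] > cs5 (solubility = 25.0 mM, k = 2.64 min⁻¹)
    substrate → decomposition product (k = 3.13 × 10⁻⁴ min⁻¹)

Reckoned with the κ of the ochre run, n contains no charge, so for the neighbouring flask at 0.18 M it again gives 98.2 % at 30 s. The computed share in that neighbouring flask is 98.3 %.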